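The numbers in the tables are simulated for an exercise, and the scatter is random.

No constant of this flask is given, so I read one from the delta run, where target falls from 14.3 % at 50.0 s to 11.0 % at 90.0 s. I treat the catalysed steps as a pre-equilibrium by then and reckon with what they leave free: a pool of substrate, target and isomer of the product, shrinking through the uncatalysed step. The reading gives 0.00656 s⁻¹ for d, the drain rate, the first-order loss of that pool, which I assume carries over to this flask and to a flask with a lower charge of substrate.

- delta: substrate 0.23 M; precatalyst 0.2 mol%; run made earlier
- flask: substrate 0.23 M; precatalyst 0.1 mol%; time 8.0 min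

delta run (percent of the substrate charged)

| time / s | target / % |
|---|---|
| 10.0 | 8.9 |
| 20.0 | 14.5 |
| 30.0 | 16.0 |
| 50.0 | 14.3 |
| 80.0 | 11.6 |
| 90.0 | 11.0 |

(readings scatter by 0.3 percentage points)

- steps thought possible: substrate + catalyst <-> target + catalyst; target + catalyst <-> isomer of the product + catalyst; isomer of the product <-> substrate; substrate -> uncatalysed product; precatalyst -> catalyst
- no earlier run changes the charge of precatalyst; that part of a forecast is a guess

- the moment within 8.0 min at which there is most target
- the amount of target, in percent of the substrate charged, at that time

Turned round: in my reckoning, for this flask to keep the peak of 16.0 % read at 30.0 s in the delta run, exp(-d·Δt) over the added time Δt would have to stand near one. If the catalysed steps run at half speed, which is a guess, I put the peak in this flask at 1.00 min. The factor is then 0.821, and my own height is 13.1 %.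

The forecast gives 0.95 min (0.75 min to 1.25 min) and 16 % (14.8 % to 17.3 %), higher than mine, on the ground that “Peak height depends on rate ratios, so it stays about 16%”.

    substrate + catalyst ⇌ target + catalyst, rate k1*[substrate]*[catalyst] forward; the back reaction follows from the equilibrium constant (K = 0.350, k = 31.0 L mol⁻¹ s⁻¹)
    target + catalyst ⇌ isomer of the product + catalyst, rate k2*[catalyst]*[target] forward; the back reaction follows from the equilibrium constant (K = 0.780, k = 100 L mol⁻¹ s⁻¹)
    isomer of the product ⇌ substrate (k = 0.230 s⁻¹)
    substrate → uncatalysed product (k = 0.0140 s⁻¹)
    precatalyst → catalyst (k = 0.190 s⁻¹)

The flask reaches its most target, 14.0 %, at 0.758 min, earlier than either estimate; at that moment substrate stands at 39.0 % and uncatalysed product at 36.0 %. In the flask the passing of substrate into uncatalysed product runs on past the peak, with 88 % of its turnover up to 8.0 min behind it after 4.00 min. The drain rate, applied from the start, gives 95.7 % uncatalysed product at 8.0 min; the flask holds 98.1 %, and the neighbour with 0.058 M of substrate holds 97.2 %.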